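**Retrosynthetic overview**

1. Ring A of selaginellin U carries four contiguous substituted carbons (C1 methyl, C2 arylethynyl, C3 bearing the quinone methide carbon C7, C4 ring B) and a single unsubstituted CH=CH edge, C5–C6. Ring A is therefore cut at C5=C6 and built from an open chain.
2. The C7 quinone methide comes from dehydration of a bis(4-hydroxyphenyl)carbinol, made by double aryllithium addition to a C3 ester. The C2 alkyne comes from Sonogashira coupling of the triflate of a C2 phenol. Both lead back to a salicylate.
3. The salicylate is the dehydrogenation product of a cyclohexenone keto ester, which opens at C5=C6 (ring-closing metathesis in the forward sense) to an acyclic diene keto ester.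
4. The diene keto ester comes from iridium-catalysed branched allylation of ethyl 4-methyl-3-oxohex-5-enoate (from 2-methylbut-3-enoic acid and potassium ethyl malonate) with the ethyl carbonate of 4-methoxycinnamyl alcohol.
5. Ring order: all anisyl rings are bought. Ring A is the only ring made (closed in step 4, aromatized in step 5). The quinone methide ring arises last from one anisyl ring.

Key step: step 4

Remark: the target has no stereocentre, so racemic 1 and the diastereomer mixtures 8 and 9 are used as such; an ethyl carbonate is chosen for 7 so that the alkoxide released in step 3 matches the ethyl ester.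

**Step 1**
Reactants: 1 2-methylbut-3-enoic acid (racemic); 2 potassium ethyl malonate
Product: 5 ethyl 4-methyl-3-oxohex-5-enoate (racemic), via acyl imidazolide 3 (not isolated), via acylmalonate half ester 4 (not isolated)
Conditions: CDI, THF, 0 °C to rt; then 2, MgCl2, THF, rt to 45 °C; cold 1 M HCl work-up
Reagents that add atoms: none
Why: Masamune–Brooks decarboxylative Claisen homologation, in which acyl imidazolide 3 C-acylates malonate 2 (held as its magnesium chelate by MgCl2) under near-neutral conditions that should leave the β,γ-alkene in place, and acylmalonate 4 loses CO2 to give the β-keto ester, whose single racemic stereocentre is erased in step 5.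

**Step 2**
Reactants: 6 (E)-3-(4-methoxyphenyl)prop-2-en-1-ol
Product: 7 ethyl (E)-3-(4-methoxyphenyl)prop-2-en-1-yl carbonate
Conditions: ClCO2Et, pyridine, CH2Cl2, 0 °C to rt
Reagents that add atoms: ethyl chloroformate, CCOC(=O)Cl
Why: Acylation of a primary allylic alcohol with a chloroformate (carbonate formation), which should leave the E-alkene and the aryl ether untouched.

**Step 3**
Reactants: 5 ethyl 4-methyl-3-oxohex-5-enoate (1.2 equiv); 7 ethyl (E)-3-(4-methoxyphenyl)prop-2-en-1-yl carbonate
Product: 8 ethyl 2-[1-(4-methoxyphenyl)prop-2-en-1-yl]-4-methyl-3-oxohex-5-enoate (diastereomer mixture)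
Conditions: [Ir(cod)Cl]2 (2 mol %), (S,S,S)-Feringa phosphoramidite [O,O'-(1,1'-binaphthalene-2,2'-diyl) N,N-bis(1-phenylethyl)phosphoramidite, either enantiomer] (4 mol %), TBD (10 mol %), THF, rt
Reagents that add atoms: none
Why: Iridium-catalysed branched-selective allylic alkylation (Tsuji–Trost type), in which ionization of the carbonate gives an allyliridium species and ethoxide, the ethoxide deprotonates the β-keto ester at its most acidic C2 position (which also shields the β,γ-alkene from base), and the stabilized enolate attacks the aryl-bearing allyl terminus as is usual for cinnamyl carbonates with iridium phosphoramidite catalysts; the new stereocentres form as a mixture and need no control because step 5 erases them.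

**Step 4**
Reactants: 8 ethyl 2-[1-(4-methoxyphenyl)prop-2-en-1-yl]-4-methyl-3-oxohex-5-enoate (diastereomer mixture)
Product: 9 ethyl 6-(4-methoxyphenyl)-3-methyl-2-oxocyclohex-4-ene-1-carboxylate (diastereomer mixture)
Conditions: second-generation Grubbs catalyst (H2IMes)(PCy3)Cl2Ru=CHPh (5 mol %), 1,4-benzoquinone (10 mol %), CH2Cl2 (0.005 M), 40 °C
Reagents that add atoms: none
Why: The ruthenium benzylidene exchanges with one terminal vinyl group of 8 to give a ruthenium alkylidene, which adds to the second vinyl group in a (2+2) cycloaddition, and cycloreversion of the ruthenacyclobutane forms the C5=C6 double bond and expels ethylene, whose escape makes the closure irreversible. The closest known reaction type is ring-closing metathesis of ketone-containing octa-1,7-dienes to cyclohexenones that are afterwards dehydrogenated to phenols. Ring A is closed as an unstrained six-membered carbocycle by joining the two alkene termini of the octa-1,7-diene chain, with the four future arene substituents already in place on C1 to C4. No stereocentre is formed, and the three existing ones may have any configuration because every diastereomer can reach the ring and step 5 erases them. The step needs chemoselectivity for closure over oligomerization and over migration of the vinyl group next to the ketone into conjugation: both alkenes are terminal and monosubstituted but allylically branched, which slows intermolecular metathesis relative to six-ring closure, and high dilution, neutral conditions and 1,4-benzoquinone as a scavenger of ruthenium hydrides should suppress isomerization.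

**Step 5**
Reactants: 9 ethyl 6-(4-methoxyphenyl)-3-methyl-2-oxocyclohex-4-ene-1-carboxylate (diastereomer mixture)
Product: 11 ethyl 3-hydroxy-4'-methoxy-4-methyl-[1,1'-biphenyl]-2-carboxylate, via dienol tautomer 10 (not isolated)
Conditions: DDQ (1.2 equiv), 1,4-dioxane, rt to 60 °C
Reagents that add atoms: none
Why: Quinone dehydrogenation, in which the β-keto ester enolizes to cyclohexa-1,4-dienol 10, DDQ abstracts hydride from the doubly allylic, benzylic C–H next to the anisyl ring and loss of a proton from the methyl-bearing carbon gives the aromatic salicylate, removing all three stereocentres.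

**Step 6**
Reactants: 11 ethyl 3-hydroxy-4'-methoxy-4-methyl-[1,1'-biphenyl]-2-carboxylate
Product: 12 ethyl 4'-methoxy-4-methyl-3-{[(trifluoromethyl)sulfonyl]oxy}-[1,1'-biphenyl]-2-carboxylate
Conditions: Tf2O, pyridine, CH2Cl2, 0 °C to rt
Reagents that add atoms: triflic anhydride, O=S(=O)(OS(=O)(=O)C(F)(F)F)C(F)(F)F
Why: O-sulfonylation of the phenol with triflic anhydride and pyridine, the standard triflation of salicylates, in which the reactive anhydride should overcome the hydrogen bond to the ester and the two ortho substituents.

**Step 7**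
Reactants: 12 ethyl 4'-methoxy-4-methyl-3-{[(trifluoromethyl)sulfonyl]oxy}-[1,1'-biphenyl]-2-carboxylate; 13 1-ethynyl-4-methoxybenzene
Product: 14 ethyl 4'-methoxy-3-[(4-methoxyphenyl)ethynyl]-4-methyl-[1,1'-biphenyl]-2-carboxylate
Conditions: Pd(PPh3)2Cl2 (5 mol %), CuI (10 mol %), n-Bu4NI, Et3N, DMF, 70 °C
Reagents that add atoms: none
Why: Sonogashira coupling, in which zerovalent palladium inserts into the aryl C–O bond of the triflate (activated by the ortho ester), the copper acetylide of 13 transmetalates and reductive elimination forms the aryl–alkynyl bond.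

**Step 8**
Reactants: 14 ethyl 4'-methoxy-3-[(4-methoxyphenyl)ethynyl]-4-methyl-[1,1'-biphenyl]-2-carboxylate; 15 1-bromo-4-methoxybenzene (4 equiv)
Product: 18 {4'-methoxy-3-[(4-methoxyphenyl)ethynyl]-4-methyl-[1,1'-biphenyl]-2-yl}bis(4-methoxyphenyl)methanol, via 4-methoxyphenyllithium 16 (not isolated), via diaryl ketone 17 (not isolated)
Conditions: 15, n-BuLi, THF, −78 °C; then 14, −78 °C to rt; aq. NH4Cl
Reagents that add atoms: none
Why: Bromine–lithium exchange gives aryllithium 16, whose first addition to the ester gives ketone 17 after loss of ethoxide and whose second addition to this more electrophilic ketone gives the tertiary alkoxide (double addition of an organolithium to an ester); the small, strongly nucleophilic aryllithium is used in excess because the ester sits between two ortho substituents, of which the alkyne is slim.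

**Step 9**
Reactants: 18 {4'-methoxy-3-[(4-methoxyphenyl)ethynyl]-4-methyl-[1,1'-biphenyl]-2-yl}bis(4-methoxyphenyl)methanol
Product: 20 selaginellin U, via tetraphenol carbinol 19 (not isolated)
Conditions: BBr3 (10 equiv), CH2Cl2, −78 °C to rt; then ice water, NaHCO3
Reagents that add atoms: none
Why: Lewis acid-mediated cleavage of aryl methyl ethers by BBr3 (bromide attack on the O-methyl group of the boron-complexed ether) frees the four phenols, and on aqueous work-up the bis(4-hydroxyphenyl)carbinol 19 should lose water through its stabilized triarylmethyl cation to give the para-quinone methide (fuchsone formation), the form in which the target is written.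

**Compound list**

1 | 2-methylbut-3-enoic acid (racemic) | C=CC(C)C(=O)O | starting material
2 | potassium ethyl malonate | CCOC(=O)CC(=O)[O-].[K+] | starting material
3 | 1-(imidazol-1-yl)-2-methylbut-3-en-1-one (acyl imidazolide) | C=CC(C)C(=O)n1ccnc1 | intermediate
4 | 2-(ethoxycarbonyl)-4-methyl-3-oxohex-5-enoic acid (magnesium salt in the flask, drawn as the free acid) | CCOC(=O)C(C(=O)O)C(=O)C(C)C=C | intermediate
5 | ethyl 4-methyl-3-oxohex-5-enoate (racemic) | CCOC(=O)CC(=O)C(C)C=C | intermediate
6 | (E)-3-(4-methoxyphenyl)prop-2-en-1-ol | COc1ccc(/C=C/CO)cc1 | starting material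
7 | ethyl (E)-3-(4-methoxyphenyl)prop-2-en-1-yl carbonate | CCOC(=O)OC/C=C/c1ccc(OC)cc1 | intermediate
8 | ethyl 2-[1-(4-methoxyphenyl)prop-2-en-1-yl]-4-methyl-3-oxohex-5-enoate (diastereomer mixture) | CCOC(=O)C(C(C=C)c1ccc(OC)cc1)C(=O)C(C)C=C | intermediate
9 | ethyl 6-(4-methoxyphenyl)-3-methyl-2-oxocyclohex-4-ene-1-carboxylate (diastereomer mixture) | CCOC(=O)C1C(=O)C(C)C=CC1c1ccc(OC)cc1 | intermediate
10 | ethyl 2-hydroxy-6-(4-methoxyphenyl)-3-methylcyclohexa-1,4-diene-1-carboxylate (dienol tautomer of 9) | CCOC(=O)C1=C(O)C(C)C=CC1c1ccc(OC)cc1 | intermediate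
11 | ethyl 3-hydroxy-4'-methoxy-4-methyl-[1,1'-biphenyl]-2-carboxylate | CCOC(=O)c1c(O)c(C)ccc1-c1ccc(OC)cc1 | intermediate
12 | ethyl 4'-methoxy-4-methyl-3-{[(trifluoromethyl)sulfonyl]oxy}-[1,1'-biphenyl]-2-carboxylate | CCOC(=O)c1c(OS(=O)(=O)C(F)(F)F)c(C)ccc1-c1ccc(OC)cc1 | intermediate
13 | 1-ethynyl-4-methoxybenzene | C#Cc1ccc(OC)cc1 | starting material
14 | ethyl 4'-methoxy-3-[(4-methoxyphenyl)ethynyl]-4-methyl-[1,1'-biphenyl]-2-carboxylate | CCOC(=O)c1c(C#Cc2ccc(OC)cc2)c(C)ccc1-c1ccc(OC)cc1 | intermediate
15 | 1-bromo-4-methoxybenzene | COc1ccc(Br)cc1 | starting material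
16 | 4-methoxyphenyllithium | [Li]c1ccc(OC)cc1 | intermediate
17 | {4'-methoxy-3-[(4-methoxyphenyl)ethynyl]-4-methyl-[1,1'-biphenyl]-2-yl}(4-methoxyphenyl)methanone | COc1ccc(cc1)C(=O)c1c(C#Cc2ccc(OC)cc2)c(C)ccc1-c1ccc(OC)cc1 | intermediate
18 | {4'-methoxy-3-[(4-methoxyphenyl)ethynyl]-4-methyl-[1,1'-biphenyl]-2-yl}bis(4-methoxyphenyl)methanol | COc1ccc(cc1)C(O)(c1ccc(OC)cc1)c1c(C#Cc2ccc(OC)cc2)c(C)ccc1-c1ccc(OC)cc1 | intermediate
19 | 2-[hydroxybis(4-hydroxyphenyl)methyl]-3-[(4-hydroxyphenyl)ethynyl]-4-methyl-[1,1'-biphenyl]-4'-ol | Cc1ccc(-c2ccc(O)cc2)c(C(O)(c2ccc(O)cc2)c2ccc(O)cc2)c1C#Cc1ccc(O)cc1 | intermediate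
20 | selaginellin U, 4-[{4'-hydroxy-3-[(4-hydroxyphenyl)ethynyl]-4-methyl-[1,1'-biphenyl]-2-yl}(4-hydroxyphenyl)methylidene]cyclohexa-2,5-dien-1-one (no stereocentre) | Cc1ccc(-c2ccc(O)cc2)c(C(=C2C=CC(=O)C=C2)c2ccc(O)cc2)c1C#Cc1ccc(O)cc1 | target

**Step count**

Total: 9 steps. Longest linear sequence: 8 steps (steps 1 and 3 to 9; step 2 is a one-step branch).

**Steps most likely to fail, with fallbacks**

Step 4 (ring-closing metathesis). The risk is migration of the terminal alkene next to the ketone into conjugation, through ruthenium hydrides or through the enol, before the carbene closes the ring. Chelation of the propagating carbene by the 1,3-dicarbonyl unit could also stall turnover. The fallback sets out from 8 and returns at 9. The ketone of 8 is reduced with NaBH4 in EtOH at 0 °C to ethyl 3-hydroxy-2-[1-(4-methoxyphenyl)prop-2-en-1-yl]-4-methylhex-5-enoate F1. In F1 the vinyl group has no carbonyl to conjugate with and no 1,3-dicarbonyl is left to bind ruthenium. Ring-closing metathesis of this diene with the second-generation Hoveyda–Grubbs catalyst (H2IMes)Cl2Ru=CH(2-i-PrOC6H4) in CH2Cl2 at 40 °C should give ethyl 2-hydroxy-6-(4-methoxyphenyl)-3-methylcyclohex-4-ene-1-carboxylate F2. Dess–Martin oxidation of the secondary alcohol then returns keto ester 9, which goes on to step 5.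

Step 8 (double aryllithium addition). The risk is incomplete second addition at the carbonyl carbon wedged between ring B and the alkyne. On warming, the tertiary alkoxide could also cyclize onto the neighbouring alkyne. The fallback sets out from 14 and returns at 18, building the carbinol one aryl group at a time on more electrophilic carbonyls. Ester 14 is reduced with i-Bu2AlH (CH2Cl2, −78 to 0 °C) to {4'-methoxy-3-[(4-methoxyphenyl)ethynyl]-4-methyl-[1,1'-biphenyl]-2-yl}methanol F3. Oxidation with MnO2 gives 4'-methoxy-3-[(4-methoxyphenyl)ethynyl]-4-methyl-[1,1'-biphenyl]-2-carbaldehyde F4. Addition of 4-methoxyphenyllithium 16 at −78 °C gives {4'-methoxy-3-[(4-methoxyphenyl)ethynyl]-4-methyl-[1,1'-biphenyl]-2-yl}(4-methoxyphenyl)methanol F5. Dess–Martin oxidation gives ketone 17, this time isolated. A second addition of 16 in the presence of anhydrous CeCl3 as activating additive (THF, −78 °C) should then give carbinol 18 without warming.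

Step 7 (Sonogashira coupling). The risk is slow oxidative addition at the triflate flanked by methyl and ester groups, so that cleavage of the S–O bond by the amine and copper-mediated dimerization of the alkyne take over. The fallback sets out from 12 and 13 and returns at 14. Alkyne 13 is lithiated (n-BuLi, THF, −78 °C) and quenched with Bu3SnCl to give tributyl[(4-methoxyphenyl)ethynyl]stannane F6. F6 is coupled with triflate 12 under Stille conditions (Pd(PPh3)4, LiCl, 1,4-dioxane, 100 °C) to give 14. This removes copper, amine base and the free terminal alkyne from the flask.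

**Further compounds**

F1 | step 4 | ethyl 3-hydroxy-2-[1-(4-methoxyphenyl)prop-2-en-1-yl]-4-methylhex-5-enoate (diastereomer mixture) | CCOC(=O)C(C(C=C)c1ccc(OC)cc1)C(O)C(C)C=C
F2 | step 4 | ethyl 2-hydroxy-6-(4-methoxyphenyl)-3-methylcyclohex-4-ene-1-carboxylate (diastereomer mixture) | CCOC(=O)C1C(O)C(C)C=CC1c1ccc(OC)cc1
F3 | step 8 | {4'-methoxy-3-[(4-methoxyphenyl)ethynyl]-4-methyl-[1,1'-biphenyl]-2-yl}methanol | OCc1c(C#Cc2ccc(OC)cc2)c(C)ccc1-c1ccc(OC)cc1
F4 | step 8 | 4'-methoxy-3-[(4-methoxyphenyl)ethynyl]-4-methyl-[1,1'-biphenyl]-2-carbaldehyde | O=Cc1c(C#Cc2ccc(OC)cc2)c(C)ccc1-c1ccc(OC)cc1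
F5 | step 8 | {4'-methoxy-3-[(4-methoxyphenyl)ethynyl]-4-methyl-[1,1'-biphenyl]-2-yl}(4-methoxyphenyl)methanol (racemic) | COc1ccc(cc1)C(O)c1c(C#Cc2ccc(OC)cc2)c(C)ccc1-c1ccc(OC)cc1
F6 | step 7 | tributyl[(4-methoxyphenyl)ethynyl]stannane | CCCC[Sn](CCCC)(CCCC)C#Cc1ccc(OC)cc1
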